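## The problem

The target 29 is a flavonol ether: a chromen-4-one (rings A and C) carrying a phenyl ring B at C2. It is fully aromatic and has no stereocentre, so every difficulty is one of position. Ring A bears four contiguous oxygens (O1 at C8a, 7-OH, 6-OMe, 5-OH) with the methoxy group between two free hydroxyls. A ring closure onto an unsymmetrical polyphenol can therefore give the 8-methoxy isomer, and the oxygen that becomes O1 has to be marked unambiguously. The C3 methoxy group is best carried in a building block, not installed by late methylation beside three phenols. Ring B has its 4'-hydroxyl flanked by two prenyl groups, and double ortho C-prenylation of a phenol is unselective (O-alkylation, reverse prenylation, over-alkylation). The prenyl alkenes exclude hydrogenolysis, strong oxidants and hot Brønsted acid late in the route, and a free phenol next to a prenyl group closes to a chroman under acid. The enabling feature is the local symmetry of ring B: hydrogen at C2' and C6', prenyl at C3' and C5', oxygen at C4'. That is the pattern of a 3,5-diprenyl-4-pyranone whose ring oxygen is exchanged for C1'. C1' can be the methyl carbon of a 2-methylchromone, which is acidic by vinylogy with the C4 carbonyl and is the only nucleophilic carbon once C3 carries its methoxy group.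

## Retrosynthesis

**Target 29 from 28 and 27.** The last bonds cut are the 4'-O–Si bond and the two O–CH2 bonds of the methoxymethyl (MOM) ethers at O5 and O7. The order matters: acid removes the MOM groups from 27 while the hindered silyl ether still covers the 4'-oxygen (giving 28), and fluoride then frees the phenol. A one-pot acidic deprotection would be shorter but would expose a free phenol between two prenyl groups to acid.

**27 from chromone 21 and pyranone 9 (key disconnection).** Both C1'–C2' and C1'–C6' are cut, so ring B dissolves into the methyl carbon of 21 and the five ring carbons of 9. The neighbouring cuts (C2–C1' by cross-coupling, or ring C by acyl transfer and cyclodehydration) all need a ready-made 4-oxygenated 3,5-diprenylaryl unit, so they keep the ortho-prenylation problem. Here the prenyl groups arrive on an open-chain ketone. The forward reaction has to add the lateral dienolate of 21 to C2 of the 4-silyloxypyrylium ion from 9, open the 2H-pyran and reclose it by aldol condensation. This is not established chemistry and is the main risk of the plan.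

**Pyranone 9 from ketone 6, diester 4, monoprenyl diester 3, and 1 with 2.** The ring O–C bonds and the C2–C3 and C5–C6 bonds of 9 are cut, leaving the symmetric ketone 6 and two molecules of ethyl formate 7. Ketone 6 goes back, by loss of two ester groups, to the bis-prenylated 3-oxoglutarate 4. Diester 4 is cut at one C–prenyl bond to the monoprenyl diester 3 and prenyl bromide 2, and 3 is cut in the same way to diethyl 1,3-acetonedicarboxylate 1 and a second molecule of 2. Each alkylation is its own step and consumes one equivalent of the bromide, so that geminally dialkylated material can be removed before the second prenyl group enters. Both prenyl groups are thus introduced by C-alkylation of a β-keto ester, the most dependable way to make these bonds, and the symmetry of 9 removes any regiochemical question.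

**Chromone 21 from hydroxy ketone 18 and amide acetal 19.** O1–C2 and C2–C3 are cut. N,N-Dimethylacetamide dimethyl acetal 19 supplies C2 and the methyl group under neutral conditions that spare the MOM ethers. Because 18 has a single free phenol, only the 6-methoxy chromone can form.

**18 from 17, and 17 from 14 and amide 15.** The aryl–carbonyl bond (C4a–C4) is cut. Ring lithiation of 14 can only occur between a MOM ether and the benzyl ether, and the N-methoxy-N-methylamide 15 brings C4, C3 and the C3 methoxy group in one piece. The benzyl group marks the future O1 and is removed by hydrogenolysis (17 to 18) while no alkene is present. A Friedel–Crafts or Hoesch acylation of the free triphenol would be shorter but would leave the 6- versus 8-methoxy question open.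

**14 from phenol 13, 11 and 2-methoxyresorcinol 10.** The C–O bond at the future C8a is cut back to a C–H bond. The only unhindered C–H of 11 is borylated and oxidised to give 13. This takes two steps from 10, against four (protection, reduction, oxidation, Baeyer–Villiger) from a 4-O-methylgallate ester.

## Roads not taken

**Alternative 1: ring A from a cyclobutenone.** The cut is at C8–C8a and C4a–C5. The stannylpyranone A1 and the chlorocyclobutenone A2 would be coupled with zerovalent palladium and a weakly donating phosphine. On warming, the cyclobutenone opens to a dienylketene that closes onto pyranone C5 and tautomerises to the phenol A3.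
- Merits: the oxygen pattern of ring A is written into the four-membered ring, so the 5-OH, 6-OMe and 7-O-benzyl positions are fixed, and the reaction type is established for stannylated alkenes and heteroarenes.
- Weak points: A1 must already carry the diprenylated ring B, the C3 methoxy group and a regioselectively placed tin, so the ortho-prenylation problem moves into a long fragment synthesis. A2 needs a squaric ester with two different alkoxy groups, and the regiochemistry of its reduction and chlorination decides the methoxy position. The 4-methoxybenzyl group must finally be removed by acid or an oxidant in the presence of prenyl groups.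
- Comparison: the key step of this road is on firmer ground than the pyrylium step, and A3 is closer to the target in protecting groups. The chosen plan sets against this two short fragment syntheses from commodity chemicals, prenyl groups installed by enolate alkylation, and no tin.

**Alternative 2: carbonylative assembly of the diketone.** The cut is at C4a–C4 and C4–C3. The aryl iodide A4, carbon monoxide A6 and the enolate of the ring B ketone A5 would combine under zerovalent palladium with a wide-bite-angle diphosphine to give the 2-methoxy-1,3-diketone A7. Desilylation and cyclodehydration would then close ring C.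
- Merits: it is convergent, the C3 methoxy group is in place, and A7 is the classical flavone precursor, so the ring closure is certain.
- Weak points: no ring forms in the key step. A4 is an electron-rich iodide with two ortho substituents, so capture of the acylpalladium by a hindered α-methoxy enolate is slow and direct arylation competes. A7 is also what acylation of a hydroxy ketone followed by Baker–Venkataraman rearrangement gives without palladium or A6, so the gain is small. A5 again needs the diprenylated arene.
- Comparison: this road is more predictable than the chosen one. It is not shorter and leaves ring B unsolved, which is the problem the chosen plan addresses. Its classical counterpart serves below as the fallback.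

**Alternative 3: ring A by anionic benzannulation.** The cut is at C7–C8 and C5–C6. The lateral anion of the pyranone ester A8 would be acylated by methyl methoxyacetate A9, and the new ketone enolate would close onto the ring ester to give A10, the 4'-O-MOM ether of the target.
- Merits: ring A appears with its 5- and 7-hydroxyls free and the 6-methoxy group fixed by connectivity, so one deprotection finishes the synthesis. This end-game is better than that of the chosen plan.
- Weak points: A8 is a pentasubstituted pyranone bearing the diprenylated ring B, and making it is long. After acylation the most acidic site is the methylene between pyranone and ketone, whereas closure needs the α-methoxy carbon, so a dianion is required. A9 also self-condenses.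
- Comparison: this is the mirror image of the chosen idea (a pyranone grown into a benzene ring) with a known type of key step. The chosen plan has simpler key precursors and keeps the prenyl chemistry away from any phenol.

Key step: step 11

## Route

Remark: 2-methoxyresorcinol 10, amide 15 and amide acetal 19 are taken as purchasable. Compounds 3, 4, 5, 24 and 26 are racemic or diastereomeric mixtures whose stereocentres all disappear, so no configuration is assigned.

Step 1
Reactants: 1 diethyl 1,3-acetonedicarboxylate (diethyl 3-oxopentanedioate); 2 prenyl bromide (1-bromo-3-methylbut-2-ene)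
Product: 3 diethyl 2-(3-methylbut-2-enyl)-3-oxopentanedioate (racemic)
Conditions: NaH (1.0 equiv), THF, 0 °C; then 2 (0.95 equiv), 0 °C to rt
Reagents that add atoms: none
Why: C-alkylation of a doubly activated methylene group of a 3-oxoglutarate (acetoacetic ester alkylation) with a reactive allylic bromide. Keeping the bromide as the limiting component holds back a second alkylation, and unchanged 1 is separated from 3 by distillation or chromatography.

Step 2
Reactants: 3 diethyl 2-(3-methylbut-2-enyl)-3-oxopentanedioate; 2 prenyl bromide (1-bromo-3-methylbut-2-ene)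
Product: 4 diethyl 2,4-bis(3-methylbut-2-enyl)-3-oxopentanedioate (diastereomer mixture)
Conditions: NaH (1.05 equiv), THF, 0 °C; then 2 (1.1 equiv), rt
Reagents that add atoms: none
Why: Second acetoacetic ester alkylation. The untouched CH2 of 3 is the more acidic and less hindered site, so the enolate forms there and the second prenyl group enters at the other α-carbon instead of geminally; the two stereocentres are erased in step 3.

Step 3
Reactants: 4 diethyl 2,4-bis(3-methylbut-2-enyl)-3-oxopentanedioate
Product: 6 2,10-dimethylundeca-2,9-dien-6-one, via oxo diacid 5 (not isolated)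
Conditions: KOH, EtOH/H2O, rt; then 2 M HCl to pH 2, 50 °C
Reagents that add atoms: potassium hydroxide, [K+].[OH-] (its oxygen is found only in intermediate 5)
Why: Ketonic hydrolysis: saponification followed by decarboxylation of the β-keto diacid through the cyclic six-membered transition state. Brief warming in dilute acid should leave the trisubstituted alkenes intact.

Step 4
Reactants: 6 2,10-dimethylundeca-2,9-dien-6-one; 7 ethyl formate
Product: 9 3,5-bis(3-methylbut-2-enyl)-4H-pyran-4-one, via bis-hydroxymethylene ketone 8 (not isolated)
Conditions: 7 (excess), NaH, EtOH (cat.), THF, 0 °C to rt; then 1 M HCl, Et2O, 0 °C to rt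
Reagents that add atoms: none
Why: Double Claisen formylation at both α-methylene groups (the second through the dianion), then acid-induced cyclodehydration to the aromatic 4-pyranone. This is the established passage from ketones with two α-methylene groups to 3,5-disubstituted 4-pyranones.

Step 5
Reactants: 10 2-methoxyresorcinol (2-methoxybenzene-1,3-diol)
Product: 11 2-methoxy-1,3-bis(methoxymethoxy)benzene
Conditions: MOMCl, i-Pr2NEt, CH2Cl2, 0 °C to rt
Reagents that add atoms: chloromethyl methyl ether, COCCl
Why: O-alkylation of both phenols to MOM ethers, which are stable to base and organolithiums, direct the later lithiation and leave under mild acid.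

Step 6
Reactants: 11 2-methoxy-1,3-bis(methoxymethoxy)benzene
Product: 13 4-methoxy-3,5-bis(methoxymethoxy)phenol, via arylboronate 12 (not isolated)
Conditions: [Ir(OMe)(cod)]2 (cat.), 4,4'-di-tert-butyl-2,2'-bipyridine (cat.), B2pin2 (0.6 equiv), THF, 80 °C; then aq. H2O2, NaOH, 0 °C
Reagents that add atoms: bis(pinacolato)diboron, CC1(C)OB(OC1(C)C)B1OC(C)(C)C(C)(C)O1 (boron is found only in intermediate 12); hydrogen peroxide, OO
Why: Iridium-catalysed C–H borylation is governed by sterics, and C5 is the only ring position without an ortho substituent. Alkaline peroxide then oxidises the C–B bond to the phenol in the same flask.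

Step 7
Reactants: 13 4-methoxy-3,5-bis(methoxymethoxy)phenol
Product: 14 5-(benzyloxy)-2-methoxy-1,3-bis(methoxymethoxy)benzene
Conditions: BnBr, K2CO3, DMF, rt
Reagents that add atoms: benzyl bromide, BrCc1ccccc1
Why: Williamson etherification. The benzyl group marks the oxygen that becomes O1 and can be removed by hydrogenolysis before any alkene is in the molecule.

Step 8
Reactants: 14 5-(benzyloxy)-2-methoxy-1,3-bis(methoxymethoxy)benzene; 15 N,2-dimethoxy-N-methylacetamide
Product: 17 1-[6-(benzyloxy)-3-methoxy-2,4-bis(methoxymethoxy)phenyl]-2-methoxyethan-1-one, via aryllithium 16 (not isolated)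
Conditions: n-BuLi, THF, 0 °C; then 15, −78 °C to 0 °C; aq. NH4Cl
Reagents that add atoms: n-butyllithium, [Li]CCCC (lithium is found only in intermediate 16)
Why: Directed ortho-metalation: the two equivalent ring C–H bonds lie between a MOM ether and the benzyloxy group, both of which coordinate lithium. The aryllithium acylates the N-methoxy-N-methylamide once, because the chelated tetrahedral adduct survives until work-up.

Step 9
Reactants: 17 1-[6-(benzyloxy)-3-methoxy-2,4-bis(methoxymethoxy)phenyl]-2-methoxyethan-1-one
Product: 18 1-[6-hydroxy-3-methoxy-2,4-bis(methoxymethoxy)phenyl]-2-methoxyethan-1-one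
Conditions: H2 (1 atm), 10% Pd/C, EtOAc, rt
Reagents that add atoms: none
Why: Hydrogenolysis of the benzyl aryl ether; the MOM ethers and the hindered, hydrogen-bonded aryl ketone should not react at ambient pressure. Only one phenol is now free, and it is the one next to the ring C–H.

Step 10
Reactants: 18 1-[6-hydroxy-3-methoxy-2,4-bis(methoxymethoxy)phenyl]-2-methoxyethan-1-one; 19 N,N-dimethylacetamide dimethyl acetal (1,1-dimethoxy-N,N-dimethylethanamine)
Product: 21 3,6-dimethoxy-5,7-bis(methoxymethoxy)-2-methyl-4H-chromen-4-one, via enaminone 20 (not isolated)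
Conditions: 19 (3 equiv), toluene, 110 °C
Reagents that add atoms: none
Why: Amide acetal condensation at the activated methylene gives the enaminone; the single free phenol adds to its β-carbon and dimethylamine is lost, closing ring C (chromone synthesis from o-hydroxyaryl ketones and amide acetals). The conditions are neutral, so the MOM ethers stay, and only the 6-methoxy isomer can form.

Step 11
Reactants: 21 3,6-dimethoxy-5,7-bis(methoxymethoxy)-2-methyl-4H-chromen-4-one; 9 3,5-bis(3-methylbut-2-enyl)-4H-pyran-4-one
Product: 27 2-[4-(tert-butyldimethylsilyloxy)-3,5-bis(3-methylbut-2-enyl)phenyl]-3,6-dimethoxy-5,7-bis(methoxymethoxy)-4H-chromen-4-one, via lithium dienolate 22 (not isolated), via silyloxypyrylium triflate 23 (not isolated), via 2H-pyran adduct 24 (not isolated), via ring-opened dienal 25 (not isolated), via cyclohexadienol aldol 26 (not isolated)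
Conditions: 9 (1.2 equiv), TBSOTf (1.1 equiv), CH2Cl2, 0 °C; separately 21, LiN(SiMe3)2, THF, −78 °C; dienolate added to the pyrylium solution at −78 °C; then DBU, −78 °C to rt
Reagents that add atoms: tert-butyldimethylsilyl trifluoromethanesulfonate, CC(C)(C)[Si](C)(C)OS(=O)(=O)C(F)(F)F; lithium bis(trimethylsilyl)amide, [Li]N([Si](C)(C)C)[Si](C)(C)C (lithium is found only in intermediate 22)
Why: Proposed new method: TBSOTf O-silylates pyranone 9 to the 4-silyloxypyrylium triflate 23, prepared apart from 21 and with 9 in slight excess so that no free silyl triflate reaches the MOM ethers; the lithium dienolate 22 then adds through its exocyclic carbon to C2 of 23, the position at which carbon nucleophiles add to 4-silyloxypyrylium ions, giving 2H-pyran 24 and the C1'–C2' bond. Adduct 24 opens to dienal 25 either by thermal 6π electrocyclic ring opening or, once DBU removes a proton from the doubly activated CH2, by E1cB expulsion of the ring oxygen as an enolate. The same carbanion, stabilised by vinylogy with the chromone carbonyl, closes onto the aldehyde carbon (C1'–C6', a 6-exo-trig aldol addition, equivalently a 6π closure of the trienolate) to give 26, and loss of water aromatises ring B with the silyl ether already on C4'. The closest known reaction types are the conversion of pyrylium salts into benzenes by nitromethane or other methylene-active carbanions through this same addition, ring-opening and aldol sequence, and the addition of silyl enol ethers and organometallics to C2 of 4-silyloxypyrylium ions; new are the vinylogous ketone enolate as the one-carbon donor and a pyrylium ion unsubstituted at C2 and C6. No stereocentre survives: C2 of 24 and both sp3 centres of 26 are erased on aromatisation, and the C2'=C3' geometry of 25 can equilibrate through the delocalised anion if it is formed with the wrong sense for closure. Attack at C2 and not C4 of 23 is secured by the donor silyloxy group at C4 and its two flanking prenyl groups; attack through the exocyclic carbon of 22 is secured by the methoxy group on C3; C2 and C6 of the symmetric pyrylium ion are equivalent. Should silyl transfer to the dienolate oxygen compete, the resulting silyl dienol ether is itself a nucleophile of the known kind toward 23.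

Step 12
Reactants: 27 2-[4-(tert-butyldimethylsilyloxy)-3,5-bis(3-methylbut-2-enyl)phenyl]-3,6-dimethoxy-5,7-bis(methoxymethoxy)-4H-chromen-4-one
Product: 28 2-[4-(tert-butyldimethylsilyloxy)-3,5-bis(3-methylbut-2-enyl)phenyl]-5,7-dihydroxy-3,6-dimethoxy-4H-chromen-4-one
Conditions: conc. HCl (cat.), MeOH/THF, 40 °C
Reagents that add atoms: none
Why: Acid-catalysed acetal exchange with methanol removes both MOM groups, the one next to the carbonyl fastest. The aryl silyl ether, hindered by two ortho substituents and weakly basic at oxygen, should stay on and keeps the 4'-oxygen from adding to a protonated prenyl group.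

Step 13
Reactants: 28 2-[4-(tert-butyldimethylsilyloxy)-3,5-bis(3-methylbut-2-enyl)phenyl]-5,7-dihydroxy-3,6-dimethoxy-4H-chromen-4-one
Product: 29 5,7-dihydroxy-2-[4-hydroxy-3,5-bis(3-methylbut-2-enyl)phenyl]-3,6-dimethoxy-4H-chromen-4-one (CNP0236361.0)
Conditions: Bu4NF, AcOH, THF, 0 °C
Reagents that add atoms: none
Why: Fluoride cleaves the aryl silyl ether (strong Si–F bond, phenoxide leaving group). Acetic acid buffers the phenoxides, so the electron-rich product is not held under basic conditions.

## Compound list

1 | diethyl 1,3-acetonedicarboxylate | CCOC(=O)CC(=O)CC(=O)OCC | starting material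
2 | prenyl bromide | CC(C)=CCBr | starting material
3 | diethyl 2-(3-methylbut-2-enyl)-3-oxopentanedioate (racemic) | CCOC(=O)CC(=O)C(CC=C(C)C)C(=O)OCC | intermediate
4 | diethyl 2,4-bis(3-methylbut-2-enyl)-3-oxopentanedioate (diastereomer mixture) | CCOC(=O)C(CC=C(C)C)C(=O)C(CC=C(C)C)C(=O)OCC | intermediate
5 | 2,4-bis(3-methylbut-2-enyl)-3-oxopentanedioic acid (diastereomer mixture) | OC(=O)C(CC=C(C)C)C(=O)C(CC=C(C)C)C(=O)O | intermediate (not isolated)
6 | 2,10-dimethylundeca-2,9-dien-6-one | CC(C)=CCCC(=O)CCC=C(C)C | intermediate
7 | ethyl formate | CCOC=O | starting material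
8 | 1,5-dihydroxy-2,4-bis(3-methylbut-2-enyl)penta-1,4-dien-3-one (enol geometry undefined) | O=C(C(CC=C(C)C)=CO)C(CC=C(C)C)=CO | intermediate (not isolated)
9 | 3,5-bis(3-methylbut-2-enyl)-4H-pyran-4-one | O=c1c(CC=C(C)C)cocc1CC=C(C)C | intermediate
10 | 2-methoxyresorcinol | COc1c(O)cccc1O | starting material
11 | 2-methoxy-1,3-bis(methoxymethoxy)benzene | COCOc1cccc(OCOC)c1OC | intermediate
12 | 2-[4-methoxy-3,5-bis(methoxymethoxy)phenyl]-4,4,5,5-tetramethyl-1,3,2-dioxaborolane | COCOc1cc(B2OC(C)(C)C(C)(C)O2)cc(OCOC)c1OC | intermediate (not isolated)
13 | 4-methoxy-3,5-bis(methoxymethoxy)phenol | COCOc1cc(O)cc(OCOC)c1OC | intermediate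
14 | 5-(benzyloxy)-2-methoxy-1,3-bis(methoxymethoxy)benzene | COCOc1cc(OCc2ccccc2)cc(OCOC)c1OC | intermediate
15 | N,2-dimethoxy-N-methylacetamide | COCC(=O)N(C)OC | starting material
16 | [6-(benzyloxy)-3-methoxy-2,4-bis(methoxymethoxy)phenyl]lithium | [Li]c1c(OCOC)c(OC)c(OCOC)cc1OCc1ccccc1 | intermediate (not isolated)
17 | 1-[6-(benzyloxy)-3-methoxy-2,4-bis(methoxymethoxy)phenyl]-2-methoxyethan-1-one | COCC(=O)c1c(OCc2ccccc2)cc(OCOC)c(OC)c1OCOC | intermediate
18 | 1-[6-hydroxy-3-methoxy-2,4-bis(methoxymethoxy)phenyl]-2-methoxyethan-1-one | COCC(=O)c1c(O)cc(OCOC)c(OC)c1OCOC | intermediate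
19 | N,N-dimethylacetamide dimethyl acetal | CC(OC)(OC)N(C)C | starting material
20 | 3-(dimethylamino)-1-[6-hydroxy-3-methoxy-2,4-bis(methoxymethoxy)phenyl]-2-methoxybut-2-en-1-one (alkene geometry undefined) | COCOc1cc(O)c(C(=O)C(OC)=C(C)N(C)C)c(OCOC)c1OC | intermediate (not isolated)
21 | 3,6-dimethoxy-5,7-bis(methoxymethoxy)-2-methyl-4H-chromen-4-one | Cc1oc2cc(OCOC)c(OC)c(OCOC)c2c(=O)c1OC | intermediate
22 | lithium 3,6-dimethoxy-5,7-bis(methoxymethoxy)-2-methylidene-2H-chromen-4-olate | [Li]OC1=C(OC)C(=C)Oc2cc(OCOC)c(OC)c(OCOC)c12 | intermediate (not isolated)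
23 | 4-(tert-butyldimethylsilyloxy)-3,5-bis(3-methylbut-2-enyl)pyrylium trifluoromethanesulfonate | CC(C)=CCc1c[o+]cc(CC=C(C)C)c1O[Si](C)(C)C(C)(C)C.[O-]S(=O)(=O)C(F)(F)F | intermediate (not isolated)
24 | 2-{[4-(tert-butyldimethylsilyloxy)-3,5-bis(3-methylbut-2-enyl)-2H-pyran-2-yl]methyl}-3,6-dimethoxy-5,7-bis(methoxymethoxy)-4H-chromen-4-one (racemic) | COCOc1cc2oc(CC3OC=C(CC=C(C)C)C(O[Si](C)(C)C(C)(C)C)=C3CC=C(C)C)c(OC)c(=O)c2c(OCOC)c1OC | intermediate (not isolated)
25 | 3-(tert-butyldimethylsilyloxy)-6-[3,6-dimethoxy-5,7-bis(methoxymethoxy)-4-oxo-4H-chromen-2-yl]-2,4-bis(3-methylbut-2-enyl)hexa-2,4-dienal (formyl carbon and C4 cis across C2=C3; C4=C5 geometry undefined) | COCOc1cc2oc(CC=C(CC=C(C)C)/C(O[Si](C)(C)C(C)(C)C)=C(CC=C(C)C)\C=O)c(OC)c(=O)c2c(OCOC)c1OC | intermediate (not isolated)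
26 | 2-[4-(tert-butyldimethylsilyloxy)-6-hydroxy-3,5-bis(3-methylbut-2-enyl)cyclohexa-2,4-dien-1-yl]-3,6-dimethoxy-5,7-bis(methoxymethoxy)-4H-chromen-4-one (diastereomer mixture) | COCOc1cc2oc(C3C=C(CC=C(C)C)C(O[Si](C)(C)C(C)(C)C)=C(CC=C(C)C)C3O)c(OC)c(=O)c2c(OCOC)c1OC | intermediate (not isolated)
27 | 2-[4-(tert-butyldimethylsilyloxy)-3,5-bis(3-methylbut-2-enyl)phenyl]-3,6-dimethoxy-5,7-bis(methoxymethoxy)-4H-chromen-4-one | COCOc1cc2oc(-c3cc(CC=C(C)C)c(O[Si](C)(C)C(C)(C)C)c(CC=C(C)C)c3)c(OC)c(=O)c2c(OCOC)c1OC | intermediate
28 | 2-[4-(tert-butyldimethylsilyloxy)-3,5-bis(3-methylbut-2-enyl)phenyl]-5,7-dihydroxy-3,6-dimethoxy-4H-chromen-4-one | COc1c(O)cc2oc(-c3cc(CC=C(C)C)c(O[Si](C)(C)C(C)(C)C)c(CC=C(C)C)c3)c(OC)c(=O)c2c1O | intermediate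
29 | 5,7-dihydroxy-2-[4-hydroxy-3,5-bis(3-methylbut-2-enyl)phenyl]-3,6-dimethoxy-4H-chromen-4-one | COc1c(O)cc2oc(-c3cc(CC=C(C)C)c(O)c(CC=C(C)C)c3)c(OC)c(=O)c2c1O | target

## Step count and weak points

Total: 13 steps (4 to pyranone 9, 6 to chromone 21, 3 from the union). Longest linear sequence: 9 steps (10 to 29 through steps 5 to 13).

**Step 11 (key step, proposed new method).** Three processes can defeat it. The dienolate may take the silyl group from the pyrylium oxygen instead of attacking C2. The ring-opened dienal may be consumed by intermolecular aldol or Michael reactions faster than it closes. The vinylogous silyl ester may also be desilylated before closure; this last process is harmless, because the phenol it gives converges on 29 in the last steps. The fallback abandons the pyranone and closes ring C last by known flavone chemistry, setting out from hydroxy ketone 18 and rejoining the route at target 29. Purchasable methyl 4-hydroxy-3,5-diiodobenzoate is converted into its MOM ether, methyl 3,5-diiodo-4-(methoxymethoxy)benzoate F1. A double Stille coupling with tributyl(3-methylbut-2-enyl)stannane and Pd(PPh3)4 gives methyl 4-(methoxymethoxy)-3,5-bis(3-methylbut-2-enyl)benzoate F2, and LiOH gives 4-(methoxymethoxy)-3,5-bis(3-methylbut-2-enyl)benzoic acid F3. Carbodiimide esterification of 18 with F3 gives 4-methoxy-2-(methoxyacetyl)-3,5-bis(methoxymethoxy)phenyl 4-(methoxymethoxy)-3,5-bis(3-methylbut-2-enyl)benzoate F4. LiN(SiMe3)2 effects Baker–Venkataraman acyl migration to 1-[6-hydroxy-3-methoxy-2,4-bis(methoxymethoxy)phenyl]-2-methoxy-3-[4-(methoxymethoxy)-3,5-bis(3-methylbut-2-enyl)phenyl]propane-1,3-dione F5, whose single free phenol fixes the ring oxygen. Warm acetic acid with NaOAc dehydrates it to 3,6-dimethoxy-5,7-bis(methoxymethoxy)-2-[4-(methoxymethoxy)-3,5-bis(3-methylbut-2-enyl)phenyl]-4H-chromen-4-one F6, and mild methanolic HCl gives 29. This fallback accepts that the 4'-oxygen is unprotected during the acid step.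

**Step 4.** The second formylation may stall because the first formyl enolate resists further deprotonation, and the acid used for ring closure may protonate a prenyl alkene. The fallback sets out from ketone 6 and returns at pyranone 9. Heating 6 with tert-butoxybis(dimethylamino)methane gives 1,5-bis(dimethylamino)-2,4-bis(3-methylbut-2-enyl)penta-1,4-dien-3-one F7, which aqueous acetic acid hydrolyses and cyclises to 9.

**Step 8.** Deprotonation at the benzylic CH2, followed by Wittig rearrangement, may compete with ring lithiation. The fallback sets out from phenol 13 and returns at ketone 17. N-Bromosuccinimide gives 2-bromo-4-methoxy-3,5-bis(methoxymethoxy)phenol F8, and benzylation gives 1-(benzyloxy)-2-bromo-4-methoxy-3,5-bis(methoxymethoxy)benzene F9. Bromine–lithium exchange with n-BuLi at −78 °C, which outruns any deprotonation, then generates aryllithium 16, and acylation with 15 gives 17.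

**Step 10.** Condensation of the amide acetal at a hindered α-methoxy methylene may be slow, and methyl transfer from the acetal to the phenol may intervene. The fallback sets out from 18 and returns at chromone 21. Acetic anhydride and pyridine give 4-methoxy-2-(methoxyacetyl)-3,5-bis(methoxymethoxy)phenyl acetate F10. LiN(SiMe3)2 brings about Baker–Venkataraman migration to 1-[6-hydroxy-3-methoxy-2,4-bis(methoxymethoxy)phenyl]-2-methoxybutane-1,3-dione F11, and warm acetic acid with NaOAc closes it to 21.

**Step 12.** Acid may remove the silyl ether too, after which the free 4'-phenol can add to a protonated prenyl group (chroman formation); methanol may also add to a prenyl alkene. The fallback sets out from 27 and returns at target 29 without Brønsted acid. Trimethylsilyl triflate with 2,2'-bipyridyl in CH2Cl2 at 0 °C exchanges both aryl MOM ethers for trimethylsilyl ethers, giving 2-[4-(tert-butyldimethylsilyloxy)-3,5-bis(3-methylbut-2-enyl)phenyl]-3,6-dimethoxy-5,7-bis(trimethylsilyloxy)-4H-chromen-4-one F12. Bu4NF with acetic acid then removes all three silyl groups to give 29.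

## Further compounds

F1 | step 11 | methyl 3,5-diiodo-4-(methoxymethoxy)benzoate | COCOc1c(I)cc(C(=O)OC)cc1I
F2 | step 11 | methyl 4-(methoxymethoxy)-3,5-bis(3-methylbut-2-enyl)benzoate | COCOc1c(CC=C(C)C)cc(C(=O)OC)cc1CC=C(C)C
F3 | step 11 | 4-(methoxymethoxy)-3,5-bis(3-methylbut-2-enyl)benzoic acid | COCOc1c(CC=C(C)C)cc(C(=O)O)cc1CC=C(C)C
F4 | step 11 | 4-methoxy-2-(methoxyacetyl)-3,5-bis(methoxymethoxy)phenyl 4-(methoxymethoxy)-3,5-bis(3-methylbut-2-enyl)benzoate | COCC(=O)c1c(OC(=O)c2cc(CC=C(C)C)c(OCOC)c(CC=C(C)C)c2)cc(OCOC)c(OC)c1OCOC
F5 | step 11 | 1-[6-hydroxy-3-methoxy-2,4-bis(methoxymethoxy)phenyl]-2-methoxy-3-[4-(methoxymethoxy)-3,5-bis(3-methylbut-2-enyl)phenyl]propane-1,3-dione (racemic) | COCOc1cc(O)c(C(=O)C(OC)C(=O)c2cc(CC=C(C)C)c(OCOC)c(CC=C(C)C)c2)c(OCOC)c1OC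
F6 | step 11 | 3,6-dimethoxy-5,7-bis(methoxymethoxy)-2-[4-(methoxymethoxy)-3,5-bis(3-methylbut-2-enyl)phenyl]-4H-chromen-4-one | COCOc1cc2oc(-c3cc(CC=C(C)C)c(OCOC)c(CC=C(C)C)c3)c(OC)c(=O)c2c(OCOC)c1OC
F7 | step 4 | 1,5-bis(dimethylamino)-2,4-bis(3-methylbut-2-enyl)penta-1,4-dien-3-one | CN(C)C=C(CC=C(C)C)C(=O)C(CC=C(C)C)=CN(C)C
F8 | step 8 | 2-bromo-4-methoxy-3,5-bis(methoxymethoxy)phenol | COCOc1cc(O)c(Br)c(OCOC)c1OC
F9 | step 8 | 1-(benzyloxy)-2-bromo-4-methoxy-3,5-bis(methoxymethoxy)benzene | COCOc1cc(OCc2ccccc2)c(Br)c(OCOC)c1OC
F10 | step 10 | 4-methoxy-2-(methoxyacetyl)-3,5-bis(methoxymethoxy)phenyl acetate | COCC(=O)c1c(OC(C)=O)cc(OCOC)c(OC)c1OCOC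
F11 | step 10 | 1-[6-hydroxy-3-methoxy-2,4-bis(methoxymethoxy)phenyl]-2-methoxybutane-1,3-dione (racemic) | COCOc1cc(O)c(C(=O)C(OC)C(C)=O)c(OCOC)c1OC
F12 | step 12 | 2-[4-(tert-butyldimethylsilyloxy)-3,5-bis(3-methylbut-2-enyl)phenyl]-3,6-dimethoxy-5,7-bis(trimethylsilyloxy)-4H-chromen-4-one | COc1c(O[Si](C)(C)C)cc2oc(-c3cc(CC=C(C)C)c(O[Si](C)(C)C(C)(C)C)c(CC=C(C)C)c3)c(OC)c(=O)c2c1O[Si](C)(C)C
A1 | alternative 1 | 3-methoxy-2-[4-(methoxymethoxy)-3,5-bis(3-methylbut-2-enyl)phenyl]-6-(tributylstannyl)-4H-pyran-4-one | CCCC[Sn](CCCC)(CCCC)c1cc(=O)c(OC)c(-c2cc(CC=C(C)C)c(OCOC)c(CC=C(C)C)c2)o1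
A2 | alternative 1 | 4-chloro-2-methoxy-3-[(4-methoxybenzyl)oxy]cyclobut-2-en-1-one (racemic) | COC1=C(OCc2ccc(OC)cc2)C(Cl)C1=O
A3 | alternative 1 | 5-hydroxy-3,6-dimethoxy-7-[(4-methoxybenzyl)oxy]-2-[4-(methoxymethoxy)-3,5-bis(3-methylbut-2-enyl)phenyl]-4H-chromen-4-one | COCOc1c(CC=C(C)C)cc(-c2oc3cc(OCc4ccc(OC)cc4)c(OC)c(O)c3c(=O)c2OC)cc1CC=C(C)C
A4 | alternative 2 | tert-butyl[2-iodo-4-methoxy-3,5-bis(methoxymethoxy)phenoxy]dimethylsilane | COCOc1cc(O[Si](C)(C)C(C)(C)C)c(I)c(OCOC)c1OC
A5 | alternative 2 | 2-methoxy-1-[4-(methoxymethoxy)-3,5-bis(3-methylbut-2-enyl)phenyl]ethan-1-one | COCC(=O)c1cc(CC=C(C)C)c(OCOC)c(CC=C(C)C)c1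
A6 | alternative 2 | carbon monoxide | [C-]#[O+]
A7 | alternative 2 | 1-[6-(tert-butyldimethylsilyloxy)-3-methoxy-2,4-bis(methoxymethoxy)phenyl]-2-methoxy-3-[4-(methoxymethoxy)-3,5-bis(3-methylbut-2-enyl)phenyl]propane-1,3-dione (racemic) | COCOc1cc(O[Si](C)(C)C(C)(C)C)c(C(=O)C(OC)C(=O)c2cc(CC=C(C)C)c(OCOC)c(CC=C(C)C)c2)c(OCOC)c1OC
A8 | alternative 3 | methyl 5-methoxy-6-[4-(methoxymethoxy)-3,5-bis(3-methylbut-2-enyl)phenyl]-2-methyl-4-oxo-4H-pyran-3-carboxylate | COC(=O)c1c(C)oc(-c2cc(CC=C(C)C)c(OCOC)c(CC=C(C)C)c2)c(OC)c1=O
A9 | alternative 3 | methyl methoxyacetate | COCC(=O)OC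
A10 | alternative 3 | 5,7-dihydroxy-3,6-dimethoxy-2-[4-(methoxymethoxy)-3,5-bis(3-methylbut-2-enyl)phenyl]-4H-chromen-4-one | COCOc1c(CC=C(C)C)cc(-c2oc3cc(O)c(OC)c(O)c3c(=O)c2OC)cc1CC=C(C)C
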